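Ring A (C1, C10–C14, briarane numbering) is a 4-methylenecyclohexanol: with C14 as a ketone, the exocyclic C11=C20 alkene is γ,δ to it on both sides. The route rests on cutting C1–C10 and C12–C13. The key step is a one-pot Claisen rearrangement/enolate allylation of an acyclic allyl vinyl ether, an ethyl 3-allyloxy-2-methylbut-2-enoate whose allyl unit is a 2-(chloromethyl)alkenyl group bearing the preformed C7–C9/C17–C19 block. The [3,3] shift forges the hindered C1–C10 bond with both stereocentres and the C11=C20 methylene, and the new methyl ketone enolate then displaces chloride to form C12–C13, closing ring A. The ten-membered ring is closed later at C6–C7.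

Key step: step 13

Remark: briarane numbering is used throughout: C1 (quaternary, C15 methyl), C2 (O-isobutyryl), C3, C4 (OAc), C5 (C16 methyl)=C6, C7 (lactone O), C8 (OH), C9 (OAc), C10, C11 (=C20), C12, C13, C14 (OAc), C17 (C18 methyl), C19 (lactone C=O). The target SMILES is read as the 1R,2S,4R,5Z,7S,8S,9S,10S,14S,17R isomer.

Step 1
Reactants: 1 2,2-dimethyl-1,3-dioxan-5-one; 2 SAMP, (S)-1-amino-2-(methoxymethyl)pyrrolidine
Product: 3 dioxanone SAMP hydrazone
Conditions: PhH, reflux, Dean–Stark
Reagents that add atoms: none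
Why: Hydrazone condensation installs the chiral auxiliary for the asymmetric α-alkylation of the C7–C8–C9 ketone unit.

Step 2
Reactants: 3 dioxanone SAMP hydrazone; 4 benzyl chloromethyl ether
Product: 5 C9-alkylated SAMP hydrazone
Conditions: t-BuLi, THF, −78 °C; then 4, −100 °C → rt
Reagents that add atoms: none
Why: SAMP-hydrazone alkylation, in which the chelated lithium azaenolate is alkylated on the face away from the methoxymethyl arm, should set C9 and attach C10 as a benzyloxymethyl group.

Step 3
Reactants: 5 C9-alkylated SAMP hydrazone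
Product: 6 (S)-4-[(benzyloxy)methyl]-2,2-dimethyl-1,3-dioxan-5-one
Conditions: sat. aq. oxalic acid, Et2O, rt
Reagents that add atoms: water, O
Why: Mild biphasic hydrolysis of the hydrazone should release the α-substituted ketone without epimerisation at C9 or loss of the acetonide.

Step 4
Reactants: 6 (S)-4-[(benzyloxy)methyl]-2,2-dimethyl-1,3-dioxan-5-one; 7 ethyl propanoate
Product: 8 aldol ester
Conditions: 7, LiN(iPr)2, THF–DMPU, −78 °C; then 6, −78 °C; AcOH quench
Reagents that add atoms: none
Why: Aldol addition of the (Z)-lithium ester enolate: equatorial attack on the dioxanone, anti to the ring C–O bonds and trans to the C9 side chain, should set C8, and the closed chair transition state with C9 as the larger ketone branch should set C17.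

Step 5
Reactants: 8 aldol ester
Product: 9 1,3-diol
Conditions: LiAlH4, THF, 0 °C
Reagents that add atoms: none
Why: Hydride reduction of the ester puts C19 at the alcohol level, so no enolisable ester has to pass the later base and hydride steps.

Step 6
Reactants: 9 1,3-diol
Product: 10 silylene benzyl ether
Conditions: tBu2Si(OTf)2, 2,6-lutidine, CH2Cl2, 0 °C → rt
Reagents that add atoms: di-tert-butylsilyl bis(trifluoromethanesulfonate), CC(C)(C)[Si](OS(=O)(=O)C(F)(F)F)(OS(=O)(=O)C(F)(F)F)C(C)(C)C
Why: Silylene formation bridges the primary C19 and tertiary C8 hydroxyls in a six-membered ring, masking the tertiary alkoxide that could otherwise attack the allylic chloride later.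

Step 7
Reactants: 10 silylene benzyl ether
Product: 11 C10 alcohol
Conditions: H2, Pd/C, EtOAc, rt
Reagents that add atoms: none
Why: Hydrogenolysis removes the benzyl ether while acetonide and silylene are inert.

Step 8
Reactants: 11 C10 alcohol
Product: 12 C10 aldehyde
Conditions: Dess–Martin periodinane, NaHCO3, CH2Cl2, 0 °C → rt
Reagents that add atoms: none
Why: Buffered Dess–Martin oxidation gives the α-alkoxy aldehyde under non-epimerising conditions.

Step 9
Reactants: 12 C10 aldehyde; 13 methyl acrylate
Product: 14 Morita–Baylis–Hillman adduct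
Conditions: 13 (excess), DABCO, MeOH, rt
Reagents that add atoms: none
Why: Morita–Baylis–Hillman reaction attaches C11, C12 and C20 to C10; the C10 carbinol configuration is irrelevant because C10 becomes trigonal in the next step.

Step 10
Reactants: 14 Morita–Baylis–Hillman adduct
Product: 15 (Z)-chloromethyl enoate
Conditions: NCS, Me2S, CH2Cl2, −20 → 0 °C
Reagents that add atoms: N-chlorosuccinimide, O=C1CCC(=O)N1Cl
Why: Corey–Kim-type activation followed by SN2′ chloride attack should give the transposed allylic chloride as the favoured (Z)-alkene, with C9 cis to CH2Cl.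

Step 11
Reactants: 15 (Z)-chloromethyl enoate
Product: 16 (Z)-2-(chloromethyl)allylic alcohol
Conditions: iBu2AlH, CH2Cl2, −78 °C
Reagents that add atoms: none
Why: 1,2-Reduction of the enoate at low temperature gives the allylic alcohol (C20–OH trans to C9) and leaves the allylic chloride untouched.

Step 12
Reactants: 16 (Z)-2-(chloromethyl)allylic alcohol; 17 ethyl 2-methylbuta-2,3-dienoate
Product: 18 allyl vinyl ether
Conditions: 17, Cs2CO3 (cat.), MeCN, 0 °C → rt
Reagents that add atoms: none
Why: Oxa-Michael addition of the alcohol to the allenoate and isomerisation into conjugation should give the (E)-β-alkoxy enoate, which brings in C13, C14, C1, C15 and C2.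

Step 13
Reactants: 18 allyl vinyl ether
Product: 20 ring A keto ester, via acyclic chloro keto ester 19 (not isolated)
Conditions: PhMe, K2CO3 (solid), 135 °C, sealed tube; then THF, LiN(SiMe3)2, −78 → 0 °C
Reagents that add atoms: none
Why: Heating triggers a [3,3]-sigmatropic (Claisen) rearrangement through a chair transition state that forms C1–C10 and moves the double bond to C11=C20; deprotonation of the only enolisable position of the α-quaternary β-keto ester 19 (the C13 methyl) then gives a lithium enolate that displaces the allylic chloride to form C12–C13. The closest known reactions are the Claisen rearrangement of O-allyl enol ethers of β-keto esters and the intramolecular alkylation of ketone enolates by allylic halides, run here in one flask as a tethered [3+3] annulation. Ring A closes in the 6-(enolendo)-exo-tet mode, and SN2 attack at C12 or SN2′ attack at the new methylene terminus give the same constitution. C1 and C10 are set together in the chair: the (E)-enol ether places the C15 methyl axial and the allyl geometry places C9 equatorial, which puts the ester (C2) trans to C9 on the new ring. The absolute sense comes from C9: A(1,3) strain with the cis CH2Cl group holds the C9–H bond in the alkene plane, and the enol ether should add to the C10 face anti to the quaternary C8. The step needs C- rather than O-alkylation and no alkylation before the rearrangement; the lithium enolate in THF and the neutral, non-nucleophilic vinyl ether of the thermal stage secure this.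

Step 14
Reactants: 20 ring A keto ester
Product: 22 ring A diol, via ring A hydroxy ester 21 (not isolated)
Conditions: LiBH(sBu)3, THF, −78 °C; then LiAlH4, −78 → 0 °C
Reagents that add atoms: none
Why: The bulky borohydride should attack the C14 ketone equatorially, avoiding the axial hydrogens at C10 and C12 as in selectride reductions of 4,4-dimethyl-3-keto steroids, to give the axial 14-alcohol trans to C15, and LiAlH4 then reduces the untouched ester to the C2 primary alcohol.

Step 15
Reactants: 22 ring A diol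
Product: 23 ring A hydroxy aldehyde
Conditions: TEMPO (cat.), PhI(OAc)2, CH2Cl2, rt
Reagents that add atoms: none
Why: Oxoammonium oxidation is selective for the primary alcohol over the hindered axial secondary one, and the aldehyde on quaternary C1 cannot enolise or eliminate.

Step 16
Reactants: 23 ring A hydroxy aldehyde
Product: 24 ring A acetoxy aldehyde
Conditions: Ac2O, DMAP, pyridine, 40 °C
Reagents that add atoms: acetic anhydride, CC(=O)OC(C)=O
Why: DMAP-catalysed acylation installs the final C14 acetate on the only free hydroxyl.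

Step 17
Reactants: 25 but-3-yn-2-ol
Product: 26 (Z)-4-iodo-3-methylbut-3-en-2-ol
Conditions: MeMgBr, CuI (cat.), THF, −20 °C → rt; then I2, −78 → 0 °C
Reagents that add atoms: methylmagnesium bromide, C[Mg]Br; iodine, II
Why: Copper-catalysed anti-carbomagnesiation of the propargylic alkoxide gives a chelated alkenyl magnesium species whose iodination fixes the (Z)-geometry (carbinol carbon cis to iodine) needed for the 5Z alkene.

Step 18
Reactants: 26 (Z)-4-iodo-3-methylbut-3-en-2-ol
Product: 27 (Z)-4-iodo-3-methylbut-3-en-2-one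
Conditions: Dess–Martin periodinane, NaHCO3, CH2Cl2, 0 °C
Reagents that add atoms: none
Why: Mild buffered oxidation of the allylic alcohol gives the methyl ketone (C3–C6 with C16) without isomerising the (Z)-iodoalkene.

Step 19
Reactants: 24 ring A acetoxy aldehyde; 27 (Z)-4-iodo-3-methylbut-3-en-2-one
Product: 28 β-hydroxy enone
Conditions: 27, (+)-Ipc2BCl, Et3N, Et2O, −78 °C; then 24, −78 → −20 °C; H2O2, pH 7 buffer
Reagents that add atoms: none
Why: Diisopinocampheylboron-mediated aldol reaction of a methyl ketone: the boron enolate of 27 should add to the Si face of the non-enolisable aldehyde under reagent control, forming C2–C3 and setting 2S.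

Step 20
Reactants: 28 β-hydroxy enone
Product: 29 C2 isobutyrate enone
Conditions: (iPrCO)2O, DMAP (cat.), pyridine, CH2Cl2, 0 °C → rt
Reagents that add atoms: isobutyric anhydride, CC(C)C(=O)OC(=O)C(C)C
Why: Acylation of the only free hydroxyl places the isobutyrate unambiguously on O2, under conditions mild enough to avoid β-elimination.

Step 21
Reactants: 29 C2 isobutyrate enone
Product: 30 C4 allylic alcohol
Conditions: (S)-Me-CBS oxazaborolidine (cat.), catecholborane, PhMe, −78 °C
Reagents that add atoms: none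
Why: Corey–Bakshi–Shibata reduction with the alkenyl group as the large and the C3 methylene as the small substituent should give the 4R alcohol, and catecholborane leaves the alkenes untouched.

Step 22
Reactants: 30 C4 allylic alcohol
Product: 31 C4 acetate
Conditions: Ac2O, DMAP (cat.), pyridine, CH2Cl2, 0 °C → rt
Reagents that add atoms: acetic anhydride, CC(=O)OC(C)=O
Why: Acetylation of the only free hydroxyl installs the final C4 acetate.

Step 23
Reactants: 31 C4 acetate
Product: 32 C7,C9-diol
Conditions: AcOH–THF–H2O (3:1:1), 45 °C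
Reagents that add atoms: none
Why: Aqueous acid hydrolyses the acetonide while the silylene, the esters and the alkenyl iodide should survive.

Step 24
Reactants: 32 C7,C9-diol
Product: 33 C7 aldehyde
Conditions: TEMPO (cat.), PhI(OAc)2, CH2Cl2, rt
Reagents that add atoms: none
Why: Oxoammonium oxidation is selective for the primary C7 alcohol over the hindered secondary C9 alcohol, and the aldehyde on quaternary C8 cannot enolise.

Step 25
Reactants: 33 C7 aldehyde
Product: 34 seco aldehyde
Conditions: Ac2O, DMAP, pyridine, rt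
Reagents that add atoms: acetic anhydride, CC(=O)OC(C)=O
Why: Acetylation of the remaining secondary hydroxyl installs the final C9 acetate before ring closure.

Step 26
Reactants: 34 seco aldehyde
Product: 35 macrocyclic C7 alcohol
Conditions: CrCl2, NiCl2 (cat.), DMSO–THF, rt, 0.002 M
Reagents that add atoms: none
Why: Nozaki–Hiyama–Kishi reaction: the alkenyl chromium species from the (Z)-alkenyl iodide adds to the C7 aldehyde with retention of alkene geometry, closing the ten-membered ring at C6–C7, and addition anti to the C8–O bond with C9 in the ring is expected to give the 7S alcohol.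

Step 27
Reactants: 35 macrocyclic C7 alcohol
Product: 36 triol
Conditions: HF·pyridine, pyridine, THF, 0 °C → rt
Reagents that add atoms: none
Why: Buffered fluoride cleaves the silylene to free the C8 and C19 hydroxyls without touching the four esters.

Step 28
Reactants: 36 triol
Product: 38 target CNP0189561.1, via lactol 37 (not isolated)
Conditions: TEMPO (cat.), PhI(OAc)2, CH2Cl2, rt
Reagents that add atoms: none
Why: Oxidative lactonisation of a 1,4-diol: the primary C19 alcohol is oxidised selectively, the aldehyde is trapped by the C7 hydroxyl as lactol 37, and further oxidation gives the γ-lactone while the tertiary C8 hydroxyl stays free.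

Compound list

1 | 2,2-dimethyl-1,3-dioxan-5-one | CC1(C)OCC(=O)CO1 | starting material
2 | SAMP, (S)-1-amino-2-(methoxymethyl)pyrrolidine | COC[C@@H]1CCCN1N | starting material
3 | dioxanone SAMP hydrazone (hydrazone of 1 with 2) | COC[C@@H]1CCCN1N=C1COC(C)(C)OC1 | intermediate
4 | benzyl chloromethyl ether | ClCOCc1ccccc1 | starting material
5 | C9-alkylated SAMP hydrazone (hydrazone of 6 with 2; ring carbon configured as in 6) | COC[C@@H]1CCCN1N=C1COC(C)(C)O[C@H]1COCc1ccccc1 | intermediate
6 | (S)-4-[(benzyloxy)methyl]-2,2-dimethyl-1,3-dioxan-5-one (dioxane C4 = C9, C5 = C8, C6 = C7) | CC1(C)OCC(=O)[C@H](COCc2ccccc2)O1 | intermediate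
7 | ethyl propanoate | CCC(=O)OCC | starting material
8 | aldol ester, ethyl (2R)-2-[(4S,5S)-4-[(benzyloxy)methyl]-5-hydroxy-2,2-dimethyl-1,3-dioxan-5-yl]propanoate | CC1(C)OC[C@@](O)([C@@H](C)C(=O)OCC)[C@H](COCc2ccccc2)O1 | intermediate
9 | 1,3-diol, (2S)-2-[(4S,5S)-4-[(benzyloxy)methyl]-5-hydroxy-2,2-dimethyl-1,3-dioxan-5-yl]propan-1-ol | CC1(C)OC[C@@](O)([C@@H](C)CO)[C@H](COCc2ccccc2)O1 | intermediate
10 | silylene benzyl ether: 1,3-dioxane acetonide (O7, O9) spiro-fused at C8 to a di-tert-butylsilylene ring (O8, O19) carrying the C17 methyl, C9 bearing CH2OBn; C8, C9, C17 as in 9 | C(OC[C@@H]1OC(C)(C)OC[C@]12O[Si](C(C)(C)C)(C(C)(C)C)OC[C@@H]2C)c1ccccc1 | intermediate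
11 | C10 alcohol (debenzylated 10) | OC[C@@H]1OC(C)(C)OC[C@]12O[Si](C(C)(C)C)(C(C)(C)C)OC[C@@H]2C | intermediate
12 | C10 aldehyde (spiro bis-acetal carbaldehyde) | O=C[C@@H]1OC(C)(C)OC[C@]12O[Si](C(C)(C)C)(C(C)(C)C)OC[C@@H]2C | intermediate
13 | methyl acrylate | C=CC(=O)OC | starting material
14 | Morita–Baylis–Hillman adduct, methyl 2-[hydroxy(spiro bis-acetal)methyl]acrylate, both C10 epimers | C=C(C(=O)OC)C(O)[C@@H]1OC(C)(C)OC[C@]12O[Si](C(C)(C)C)(C(C)(C)C)OC[C@@H]2C | intermediate
15 | (Z)-chloromethyl enoate, methyl (2Z)-2-(chloromethyl)-3-(spiro bis-acetal)prop-2-enoate | COC(=O)/C(CCl)=C/[C@@H]1OC(C)(C)OC[C@]12O[Si](C(C)(C)C)(C(C)(C)C)OC[C@@H]2C | intermediate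
16 | (Z)-2-(chloromethyl)allylic alcohol, (2Z)-2-(chloromethyl)-3-(spiro bis-acetal)prop-2-en-1-ol | OC/C(CCl)=C/[C@@H]1OC(C)(C)OC[C@]12O[Si](C(C)(C)C)(C(C)(C)C)OC[C@@H]2C | intermediate
17 | ethyl 2-methylbuta-2,3-dienoate | C=C=C(C)C(=O)OCC | starting material
18 | allyl vinyl ether, ethyl (2E)-3-{[(2Z)-2-(chloromethyl)-3-(spiro bis-acetal)prop-2-en-1-yl]oxy}-2-methylbut-2-enoate | CCOC(=O)/C(C)=C(\C)OC/C(CCl)=C/[C@@H]1OC(C)(C)OC[C@]12O[Si](C(C)(C)C)(C(C)(C)C)OC[C@@H]2C | intermediate
19 | acyclic chloro keto ester, ethyl 2-acetyl-4-(chloromethyl)-2-methyl-3-(spiro bis-acetal)pent-4-enoate, C1 and C10 as in 20 | CCOC(=O)[C@@](C)(C(C)=O)[C@H](C(=C)CCl)[C@@H]1OC(C)(C)OC[C@]12O[Si](C(C)(C)C)(C(C)(C)C)OC[C@@H]2C | intermediate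
20 | ring A keto ester, ethyl 1-methyl-3-methylidene-6-oxo-2-(spiro bis-acetal)cyclohexane-1-carboxylate, C1 R and C10 S, ester trans to C9 | C=C1CCC(=O)[C@](C)(C(=O)OCC)[C@H]1[C@@H]2OC(C)(C)OC[C@]23O[Si](C(C)(C)C)(C(C)(C)C)OC[C@@H]3C | intermediate
21 | ring A hydroxy ester (14-alcohol of 20, hydroxyl trans to C15 methyl) | C=C1CC[C@H](O)[C@](C)(C(=O)OCC)[C@H]1[C@@H]2OC(C)(C)OC[C@]23O[Si](C(C)(C)C)(C(C)(C)C)OC[C@@H]3C | intermediate
22 | ring A diol (C14 secondary and C2 primary alcohols; stereocentres as in 38) | C=C1CC[C@H](O)[C@](C)(CO)[C@H]1[C@@H]2OC(C)(C)OC[C@]23O[Si](C(C)(C)C)(C(C)(C)C)OC[C@@H]3C | intermediate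
23 | ring A hydroxy aldehyde (C2 aldehyde, C14 alcohol) | C=C1CC[C@H](O)[C@](C)(C=O)[C@H]1[C@@H]2OC(C)(C)OC[C@]23O[Si](C(C)(C)C)(C(C)(C)C)OC[C@@H]3C | intermediate
24 | ring A acetoxy aldehyde (C2 aldehyde, C14 acetate) | C=C1CC[C@H](OC(C)=O)[C@](C)(C=O)[C@H]1[C@@H]2OC(C)(C)OC[C@]23O[Si](C(C)(C)C)(C(C)(C)C)OC[C@@H]3C | intermediate
25 | but-3-yn-2-ol (racemic) | CC(O)C#C | starting material
26 | (Z)-4-iodo-3-methylbut-3-en-2-ol (racemic carbinol) | CC(O)/C(C)=C\I | intermediate
27 | (Z)-4-iodo-3-methylbut-3-en-2-one | CC(=O)/C(C)=C\I | intermediate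
28 | β-hydroxy enone (2S alcohol, C4 ketone, (Z)-C5=C6 iodoalkene) | C=C1CC[C@H](OC(C)=O)[C@](C)([C@@H](O)CC(=O)/C(C)=C\I)[C@H]1[C@@H]2OC(C)(C)OC[C@]23O[Si](C(C)(C)C)(C(C)(C)C)OC[C@@H]3C | intermediate
29 | C2 isobutyrate enone | C=C1CC[C@H](OC(C)=O)[C@](C)([C@@H](OC(=O)C(C)C)CC(=O)/C(C)=C\I)[C@H]1[C@@H]2OC(C)(C)OC[C@]23O[Si](C(C)(C)C)(C(C)(C)C)OC[C@@H]3C | intermediate
30 | C4 allylic alcohol (4R) | C=C1CC[C@H](OC(C)=O)[C@](C)([C@@H](OC(=O)C(C)C)C[C@@H](O)/C(C)=C\I)[C@H]1[C@@H]2OC(C)(C)OC[C@]23O[Si](C(C)(C)C)(C(C)(C)C)OC[C@@H]3C | intermediate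
31 | C4 acetate | C=C1CC[C@H](OC(C)=O)[C@](C)([C@@H](OC(=O)C(C)C)C[C@@H](OC(C)=O)/C(C)=C\I)[C@H]1[C@@H]2OC(C)(C)OC[C@]23O[Si](C(C)(C)C)(C(C)(C)C)OC[C@@H]3C | intermediate
32 | C7,C9-diol (acetonide removed, silylene kept) | C=C1CC[C@H](OC(C)=O)[C@](C)([C@@H](OC(=O)C(C)C)C[C@@H](OC(C)=O)/C(C)=C\I)[C@H]1[C@H](O)[C@]2(CO)O[Si](C(C)(C)C)(C(C)(C)C)OC[C@@H]2C | intermediate
33 | C7 aldehyde (C9 alcohol) | C=C1CC[C@H](OC(C)=O)[C@](C)([C@@H](OC(=O)C(C)C)C[C@@H](OC(C)=O)/C(C)=C\I)[C@H]1[C@H](O)[C@]2(C=O)O[Si](C(C)(C)C)(C(C)(C)C)OC[C@@H]2C | intermediate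
34 | seco aldehyde (C7 aldehyde, C9 acetate, C6 iodide) | C=C1CC[C@H](OC(C)=O)[C@](C)([C@@H](OC(=O)C(C)C)C[C@@H](OC(C)=O)/C(C)=C\I)[C@H]1[C@H](OC(C)=O)[C@]2(C=O)O[Si](C(C)(C)C)(C(C)(C)C)OC[C@@H]2C | intermediate
35 | macrocyclic C7 alcohol (briarane carbocycle, 7S, O8/O19 silylene) | C=C1CC[C@H](OC(C)=O)[C@]2(C)[C@@H](OC(=O)C(C)C)C[C@@H](OC(C)=O)/C(C)=C\[C@H](O)[C@]3(O[Si](C(C)(C)C)(C(C)(C)C)OC[C@@H]3C)[C@@H](OC(C)=O)[C@@H]12 | intermediate
36 | triol (C7, C8 and C19 hydroxyls free) | C=C1CC[C@H](OC(C)=O)[C@]2(C)[C@@H](OC(=O)C(C)C)C[C@@H](OC(C)=O)/C(C)=C\[C@H](O)[C@@](O)([C@@H](C)CO)[C@@H](OC(C)=O)[C@@H]12 | intermediate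
37 | lactol (C19 hemiacetal closed on O7, both C19 epimers) | C=C1CC[C@H](OC(C)=O)[C@]2(C)[C@@H](OC(=O)C(C)C)C[C@@H](OC(C)=O)/C(C)=C\[C@@H]3OC(O)[C@H](C)[C@@]3(O)[C@@H](OC(C)=O)[C@@H]12 | intermediate
38 | CNP0189561.1, (1R,2S,4R,5Z,7S,8S,9S,10S,14S,17R)-4,9,14-triacetoxy-8-hydroxy-2-isobutyryloxybriara-5,11(20)-dien-19,7-olide | C=C1CC[C@H](OC(C)=O)[C@]2(C)[C@@H](OC(=O)C(C)C)C[C@@H](OC(C)=O)/C(C)=C\[C@@H]3OC(=O)[C@H](C)[C@@]3(O)[C@@H](OC(C)=O)[C@@H]12 | target

Total step count: 28.
Longest linear sequence: 26 steps (steps 1–16 and 19–28; steps 17 and 18 make the side fragment 27).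

Steps most likely to fail

1. Step 13 (key step). The thermal stage may run partly through a boat transition state or ionise the allylic chloride, the C9 stereocentre may give poor facial selectivity, and the enolate may alkylate on oxygen. The fallback sets out from 18 and comes back at 20: the Claisen rearrangement is run alone (PhMe, 110–135 °C, or at lower temperature in a hydrogen-bond-donating solvent) and the acyclic chloro keto ester 19 is isolated and purified. The C12–C13 bond is then closed by a Tsuji–Trost cyclisation under dual catalysis by pyrrolidine and Pd(PPh3)4 with Et3N, in which the enamine of the methyl ketone attacks the π-allyl palladium complex; both allyl termini give 20. This fallback makes no new compound (F0).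

2. Step 26. The alkenyl chromium species may be reduced or oligomerise before the hindered aldehyde on quaternary C8 is reached, and the facial selectivity at C7 may be poor. The fallback sets out from 34 and comes back at 35, moving the ring closure to C5=C6. Hydrodeiodination of 34 (Bu3SnH, Pd(PPh3)4) gives the isopropenyl aldehyde F1. Intermolecular Nozaki–Hiyama–Kishi addition of vinyl iodide (CrCl2, NiCl2 cat., DMSO) gives the C7 vinyl carbinol F2. Ring-closing metathesis with a second-generation Hoveyda–Grubbs catalyst (PhMe, 80 °C, high dilution) then forms the trisubstituted C5=C6 alkene, held Z by the ten-membered ring, and gives 35.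

3. Step 4. Enolisation of the ketone by the ester enolate, retro-aldol cleavage on warming and poor control of the C17 methyl may erode this step. The fallback sets out from 6 and comes back at 9. Addition of isopropenylmagnesium bromide with CeCl3 (THF, −78 °C), again by equatorial attack trans to the C9 side chain, gives the tertiary allylic alcohol F3. Hydroboration with 9-BBN followed by NaOH/H2O2 then gives the diol 9, with C17 set by approach of the borane anti to the dioxane ring.

Further compounds

F0 | step 13 | none | none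
F1 | step 26 | isopropenyl aldehyde (34 with the C6 iodine replaced by hydrogen) | C=C1CC[C@H](OC(C)=O)[C@](C)([C@@H](OC(=O)C(C)C)C[C@@H](OC(C)=O)C(C)=C)[C@H]1[C@H](OC(C)=O)[C@]2(C=O)O[Si](C(C)(C)C)(C(C)(C)C)OC[C@@H]2C
F2 | step 26 | C7 vinyl carbinol (7S allylic alcohol from F1) | C=C1CC[C@H](OC(C)=O)[C@](C)([C@@H](OC(=O)C(C)C)C[C@@H](OC(C)=O)C(C)=C)[C@H]1[C@H](OC(C)=O)[C@]2([C@@H](O)C=C)O[Si](C(C)(C)C)(C(C)(C)C)OC[C@@H]2C
F3 | step 4 | tertiary allylic alcohol, 4-[(benzyloxy)methyl]-2,2-dimethyl-5-(prop-1-en-2-yl)-1,3-dioxan-5-ol, C8 and C9 as in 8 | CC1(C)OC[C@@](O)(C(C)=C)[C@H](COCc2ccccc2)O1
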